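**Strategy.** Everything rests on the bond between the acrylate β-carbon and the doubly allylic methine of the cyclohexene ring fused to the butenolide. That methine is one end of an allyl unit whose other end is the ring-fusion carbon bearing the lactone CH2O; the route therefore places a tertiary carbonate there. Pd(0) ionises this carbonate and the nitronate of a β-nitro ester, an umpoled acrylate β-anion already esterified to the hydroxylated cyclohexane half, attacks the methine carbon. One operation joins the halves, sets the methine trans to isopropyl, moves the alkene into the butenolide and, after loss of HNO2, reveals the (E)-acrylate. The same hydroxy lactone builds both rings.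

Key step: step 14

Assumption: the facial sense of step 1 is assigned by the usual enamine-shielding model ((R)-catalyst gives the R aldehyde); the optical rotation of 4 is to be checked before going on, and the other catalyst enantiomer used if needed.
Assumption: the Grignard reagent of step 4 and LDA in step 8 are used as pre-formed solutions.

Step 1
Reactants: 1 3-methylbutanal; 2 but-3-en-2-one
Product: 3 (2R)-5-oxo-2-(propan-2-yl)hexanal
Conditions: (R)-α,α-diphenylprolinol methyl ether (5 mol%), ethyl 3,4-dihydroxybenzoate (20 mol%), neat, 4 °C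
Reagents that add atoms: none
Why: Enamine-catalysed Michael addition; the enone adds to the enamine face not shielded by the diphenyl(methoxy)methyl group, which should fix the α-carbon as R.

Step 2
Reactants: 3 (2R)-5-oxo-2-(propan-2-yl)hexanal
Product: 4 (4R)-4-(propan-2-yl)cyclohex-2-en-1-one
Conditions: KOH (cat.), nBu4NOH (cat.), THF/Et2O/H2O, reflux
Reagents that add atoms: none
Why: Intramolecular aldol condensation of the 1,5-keto aldehyde; the stereocentre becomes C4 of the enone and should survive the brief, dilute base treatment.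

Step 3
Reactants: 4 (4R)-4-(propan-2-yl)cyclohex-2-en-1-one
Product: 5 (4R)-2-iodo-4-(propan-2-yl)cyclohex-2-en-1-one
Conditions: I2, K2CO3, DMAP (cat.), THF/H2O, rt
Reagents that add atoms: iodine, II
Why: Amine-mediated α-iodination of the enone (conjugate addition of DMAP, iodination of the enolate, elimination), a Baylis–Hillman-type process that leaves the stereocentre untouched.

Step 4
Reactants: 5 (4R)-2-iodo-4-(propan-2-yl)cyclohex-2-en-1-one
Product: 7 (1R,4R)-1-(hydroxymethyl)-2-iodo-4-(propan-2-yl)cyclohex-2-en-1-ol, via silylmethyl carbinol 6 (not isolated)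
Conditions: (iPrO)Me2SiCH2MgCl, THF, −78 → 0 °C; aq. NH4Cl; then 30% H2O2, KF, KHCO3, THF/MeOH, rt
Reagents that add atoms: (isopropoxydimethylsilyl)methylmagnesium chloride, CC(C)O[Si](C)(C)C[Mg]Cl; hydrogen peroxide, OO
Why: Tamao hydroxymethylation (1,2-Grignard addition, then Tamao–Fleming oxidation of C–Si); axial attack on the half-chair with pseudo-equatorial isopropyl should place CH2 cis and OH trans to isopropyl, and the minor epimer is to be removed by chromatography.

Step 5
Reactants: 7 (1R,4R)-1-(hydroxymethyl)-2-iodo-4-(propan-2-yl)cyclohex-2-en-1-ol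
Product: 8 (3aS,6R)-3a-hydroxy-6-(propan-2-yl)-3a,4,5,6-tetrahydro-2-benzofuran-1(3H)-one
Conditions: Pd(PPh3)4 (5 mol%), CO (1 atm), K2CO3, MeCN, 60 °C
Reagents that add atoms: carbon monoxide, [C-]#[O+]
Why: Pd-catalysed carbonylative lactonisation; the acyl-palladium from the vinyl iodide is captured 5-exo by the primary hydroxyl, while the tertiary OH (which could only give a β-lactone) stays free.

Step 6
Reactants: 8 hydroxy lactone
Product: 9 tert-butyl (3aS,6R)-1-oxo-6-(propan-2-yl)-1,4,5,6-tetrahydro-2-benzofuran-3a(3H)-yl carbonate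
Conditions: Boc2O, DMAP (cat.), CH2Cl2, rt
Reagents that add atoms: di-tert-butyl dicarbonate, CC(C)(C)OC(=O)OC(=O)OC(C)(C)C
Why: DMAP-catalysed acylation of the tertiary allylic alcohol, as used for Morita–Baylis–Hillman carbonates, turns the OH into a leaving group without touching the stereocentres.

Step 7
Reactants: 10 3-nitropropanoic acid
Product: 11 tert-butyl 3-nitropropanoate
Conditions: tert-butyl 2,2,2-trichloroacetimidate, BF3·OEt2 (cat.), CH2Cl2/cyclohexane, rt
Reagents that add atoms: tert-butyl 2,2,2-trichloroacetimidate, CC(C)(C)OC(=N)C(Cl)(Cl)Cl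
Why: Acid-catalysed tert-butylation with the imidate keeps the base-labile β-nitro acid away from base.

Step 8
Reactants: 11 tert-butyl 3-nitropropanoate
Product: 13 tert-butyl 2-(hydroxymethyl)-3-nitropropanoate (racemic), via dilithium dianion 12 (not isolated)
Conditions: LDA (2.1 equiv), THF/DMPU, −78 °C; CH2O (monomeric, THF), −78 °C; AcOH
Reagents that add atoms: formaldehyde, C=O
Why: Double deprotonation gives the nitronate/ester-enolate dianion, which cannot expel nitrite and undergoes aldol addition to formaldehyde at the ester α-carbon.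

Step 9
Reactants: 13 tert-butyl 2-(hydroxymethyl)-3-nitropropanoate
Product: 14 tert-butyl 2-({[tert-butyl(dimethyl)silyl]oxy}methyl)-3-nitropropanoate (racemic)
Conditions: TBSCl, imidazole, CH2Cl2, 0 °C
Reagents that add atoms: tert-butyl(chloro)dimethylsilane, CC(C)(C)[Si](C)(C)Cl
Why: Standard silylation of the primary alcohol under weakly basic conditions that should not trigger loss of HNO2.

Step 10
Reactants: 8 hydroxy lactone; 14 silylated nitro ester
Product: 16 cis-fused hydroxy lactone bearing the (E)-acrylate side chain, via nitro Michael adduct 15 (not isolated)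
Conditions: 14 (2 equiv), DBU (0.3 equiv), MeCN, rt; then DBU (3 equiv), rt → 40 °C
Reagents that add atoms: none
Why: Nitro-Michael addition followed by E1cB loss of nitrite (β-nitro ester as acrylate β-anion equivalent); the nitronate should add to the s-cis-locked alkylidene lactone anti to the adjacent isopropyl and on the face of the tertiary OH, protonation gives the cis-fused lactone with its carbonyl branch trans to the new side chain, and elimination gives the E-alkene with the ring trans to the ester.

Step 11
Reactants: 16 ring-A lactone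
Product: 18 4-methoxybenzyl ester of the ring-opened hydroxy acid (free tertiary OH and free CH2OH), via lithium carboxylate 17 (not isolated)
Conditions: LiOH·H2O (1.05 equiv), THF/H2O, 0 °C; evaporate; 4-methoxybenzyl chloride, NaHCO3, nBu4NI (cat.), DMF, rt
Reagents that add atoms: lithium hydroxide, [Li+].[OH-]; 4-methoxybenzyl chloride, COc1ccc(CCl)cc1
Why: Saponification of the γ-lactone then SN2 O-alkylation of the carboxylate; the tert-butyl ester and silyl ether should survive, and 18 is taken on crude because it can re-close to 16.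

Step 12
Reactants: 14 silylated nitro ester
Product: 19 2-({[tert-butyl(dimethyl)silyl]oxy}methyl)-3-nitropropanoic acid (racemic)
Conditions: 85% aq. H3PO4, toluene, rt
Reagents that add atoms: none
Why: Aqueous phosphoric acid cleaves tert-butyl esters by alkyl–oxygen fission and is expected to leave the TBS ether and the base-sensitive nitro group intact.

Step 13
Reactants: 18 diol ester; 19 nitro acid
Product: 20 nitro ester fragment (18 acylated at the primary OH by 19; both epimers at the acyl α-carbon)
Conditions: DIC, DMAP (10 mol%), CH2Cl2, 0 °C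
Reagents that add atoms: none
Why: Steglich esterification at the primary neopentyl hydroxyl (the tertiary OH does not compete); low temperature and catalytic DMAP limit loss of HNO2 from the activated acid.

Step 14
Reactants: 20 nitro ester fragment; 9 allylic carbonate
Product: 22 fully protected target, via nitro coupling adduct 21 (not isolated)
Conditions: Pd2(dba)3·CHCl3 (2.5 mol%), dppe (6 mol%), THF, rt → 40 °C; then DBU (3 equiv), 0 °C → rt
Reagents that add atoms: none
Why: Pd(0) ionises the tertiary allylic carbonate of 9 anti to the leaving group to give a 2-acyl π-allyl complex spanning the ring methine carbon, the lactone α-carbon and the ring-fusion carbon, while the liberated tert-butoxide/CO2 pair deprotonates 20 to its nitronate (Tsuji–Trost allylation of a nitroalkane under neutral conditions; the closest precedents are Pd substitutions of Morita–Baylis–Hillman carbonates). The soft nitronate attacks the secondary allyl terminus anti to palladium, so the new C–C bond forms with net retention on the face the carbonate occupied, i.e. trans to the adjacent isopropyl group, which also disfavours the other face sterically. Attack at this terminus rather than at the quaternary one is secured by sterics and by the gain of the conjugated, tetrasubstituted butenolide alkene. No ring is closed. DBU then removes the ester α-proton of 21 and expels nitrite (E1cB), giving the E-acrylate with the ring trans to the ester because the bulky ring substituent avoids the ester in the enolate. The step needs C- over O-alkylation of the nitronate and coupling faster than premature loss of HNO2 from 20; generating base only as the π-allyl forms is meant to secure both.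

Step 15
Reactants: 22 fully protected target
Product: 23 CNP0071646.2
Conditions: TFA/CH2Cl2/H2O (10:10:1), anisole, 0 °C → rt
Reagents that add atoms: none
Why: Acidolysis should remove the tert-butyl and 4-methoxybenzyl esters (alkyl–oxygen cleavage, cation trapped by anisole) and both TBS ethers in one operation, avoiding base at the doubly allylic methine and at the ester joining the halves.

**Compound list**

1 | 3-methylbutanal | CC(C)CC=O | starting material
2 | but-3-en-2-one | CC(=O)C=C | starting material
3 | (2R)-5-oxo-2-(propan-2-yl)hexanal | CC(=O)CC[C@@H](C=O)C(C)C | intermediate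
4 | (4R)-4-(propan-2-yl)cyclohex-2-en-1-one, (R)-cryptone | O=C1C=C[C@@H](C(C)C)CC1 | intermediate
5 | (4R)-2-iodo-4-(propan-2-yl)cyclohex-2-en-1-one | O=C1C(I)=C[C@@H](C(C)C)CC1 | intermediate
6 | silylmethyl carbinol, (1R,4R)-2-iodo-1-{[dimethyl(propan-2-yloxy)silyl]methyl}-4-(propan-2-yl)cyclohex-2-en-1-ol | CC(C)O[Si](C)(C)C[C@]1(O)CC[C@H](C(C)C)C=C1I | intermediate (not isolated)
7 | (1R,4R)-1-(hydroxymethyl)-2-iodo-4-(propan-2-yl)cyclohex-2-en-1-ol (CH2OH cis, OH trans to isopropyl) | OC[C@]1(O)CC[C@H](C(C)C)C=C1I | intermediate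
8 | hydroxy lactone, (3aS,6R)-3a-hydroxy-6-(propan-2-yl)-3a,4,5,6-tetrahydro-2-benzofuran-1(3H)-one | O=C1OC[C@]2(O)CC[C@H](C(C)C)C=C12 | intermediate
9 | allylic carbonate, tert-butyl (3aS,6R)-1-oxo-6-(propan-2-yl)-1,4,5,6-tetrahydro-2-benzofuran-3a(3H)-yl carbonate | O=C1OC[C@]2(OC(=O)OC(C)(C)C)CC[C@H](C(C)C)C=C12 | intermediate
10 | 3-nitropropanoic acid | OC(=O)CC[N+](=O)[O-] | starting material
11 | tert-butyl 3-nitropropanoate | CC(C)(C)OC(=O)CC[N+](=O)[O-] | intermediate
12 | dilithium dianion of 11 (nitronate/ester enolate) | CC(C)(C)OC([O-])=CC=[N+]([O-])[O-].[Li+].[Li+] | intermediate (not isolated)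
13 | tert-butyl 2-(hydroxymethyl)-3-nitropropanoate (racemic) | CC(C)(C)OC(=O)C(CO)C[N+](=O)[O-] | intermediate
14 | tert-butyl 2-({[tert-butyl(dimethyl)silyl]oxy}methyl)-3-nitropropanoate (racemic) | CC(C)(C)OC(=O)C(CO[Si](C)(C)C(C)(C)C)C[N+](=O)[O-] | intermediate
15 | nitro Michael adduct of 8 and 14 (ring configured as in 16; epimers at the two chain carbons) | O=C1OC[C@]2(O)CC[C@H](C(C)C)[C@@H](C(C(CO[Si](C)(C)C(C)(C)C)C(=O)OC(C)(C)C)[N+](=O)[O-])[C@H]12 | intermediate (not isolated)
16 | tert-butyl (2E)-2-({[tert-butyl(dimethyl)silyl]oxy}methyl)-3-[(3aS,6R,7S,7aS)-3a-hydroxy-1-oxo-6-(propan-2-yl)octahydro-2-benzofuran-7-yl]prop-2-enoate | O=C1OC[C@]2(O)CC[C@H](C(C)C)[C@@H](/C=C(\CO[Si](C)(C)C(C)(C)C)C(=O)OC(C)(C)C)[C@H]12 | intermediate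
17 | lithium carboxylate from opening of 16 | OC[C@]1(O)CC[C@H](C(C)C)[C@@H](/C=C(\CO[Si](C)(C)C(C)(C)C)C(=O)OC(C)(C)C)[C@@H]1C(=O)[O-].[Li+] | intermediate (not isolated)
18 | 4-methoxybenzyl (1S,2S,5R,6S)-6-[(1E)-3-tert-butoxy-2-({[tert-butyl(dimethyl)silyl]oxy}methyl)-3-oxoprop-1-en-1-yl]-2-hydroxy-2-(hydroxymethyl)-5-(propan-2-yl)cyclohexane-1-carboxylate | OC[C@]1(O)CC[C@H](C(C)C)[C@@H](/C=C(\CO[Si](C)(C)C(C)(C)C)C(=O)OC(C)(C)C)[C@@H]1C(=O)OCc1ccc(OC)cc1 | intermediate
19 | 2-({[tert-butyl(dimethyl)silyl]oxy}methyl)-3-nitropropanoic acid (racemic) | OC(=O)C(CO[Si](C)(C)C(C)(C)C)C[N+](=O)[O-] | intermediate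
20 | nitro ester fragment: 18 esterified at its primary OH with 19 (epimers at the acyl α-carbon) | [O-][N+](=O)CC(CO[Si](C)(C)C(C)(C)C)C(=O)OC[C@]1(O)CC[C@H](C(C)C)[C@@H](/C=C(\CO[Si](C)(C)C(C)(C)C)C(=O)OC(C)(C)C)[C@@H]1C(=O)OCc1ccc(OC)cc1 | intermediate
21 | nitro coupling adduct: 20 bonded at its nitro-bearing carbon to the butenolide ring methine (epimers at the two chain carbons) | CC(C)[C@H]1CC[C@@](O)(COC(=O)C(C([C@H]2C3=C(CC[C@@H]2C(C)C)COC3=O)[N+](=O)[O-])CO[Si](C)(C)C(C)(C)C)[C@@H](C(=O)OCc2ccc(OC)cc2)[C@@H]1/C=C(\CO[Si](C)(C)C(C)(C)C)C(=O)OC(C)(C)C | intermediate (not isolated)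
22 | protected target: ring carboxyl as 4-methoxybenzyl ester, side-chain carboxyl as tert-butyl ester, both allylic CH2OH as TBS ethers | CC(C)[C@H]1CC[C@@](O)(COC(=O)/C(=C/[C@H]2C3=C(CC[C@@H]2C(C)C)COC3=O)CO[Si](C)(C)C(C)(C)C)[C@@H](C(=O)OCc2ccc(OC)cc2)[C@@H]1/C=C(\CO[Si](C)(C)C(C)(C)C)C(=O)OC(C)(C)C | intermediate
23 | CNP0071646.2 | CC(C)[C@H]1CC[C@@](O)(COC(=O)/C(=C/[C@H]2C3=C(CC[C@@H]2C(C)C)COC3=O)CO)[C@@H](C(=O)O)[C@@H]1/C=C(\CO)C(=O)O | target

**Step count.** 15 steps in total. Longest linear sequence: 10 steps (1, 2, 3, 4, 5, 10, 11, 13, 14, 15).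

**Steps most likely to fail**

Step 14. Ionisation of the hindered tertiary carbonate may be slower than base-induced loss of nitrite from 20, so the nucleophile would be consumed as its acrylate. The DBU stage may also epimerise or deconjugate the skipped diene. Fallback: the halves are joined through the ester instead. Carbonate 9 and an excess of the simple nitro ester 14 are coupled under the same palladium conditions to give the small nitro adduct F1, which is not isolated. Brief treatment with DBU or Et3N gives the butenolide tert-butyl ester F2. Aqueous H3PO4 in toluene gives the butenolide acrylic acid F3. Steglich esterification (DIC, catalytic DMAP, CH2Cl2, 0 °C) of F3 with the primary hydroxyl of 18 gives 22. The fallback sets out from 9 (with 14 and 18) and returns to the route at 22.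

Step 10. The nitronate may fail to add to the trisubstituted, isopropyl-flanked β-carbon, or the adduct may revert. The β-hydroxy lactone may also dehydrate to the butenolide under DBU. Fallback: copper-catalysed conjugate addition of vinylmagnesium bromide to 8 (CuBr·SMe2, TMSCl, THF, −78 °C, excess reagent for the free OH) should give the vinyl lactone F4, with vinyl anti to isopropyl and a cis ring fusion. Separately, 14 with DBU in CH2Cl2 gives the silyloxymethyl acrylate F5. Cross-metathesis of F4 with F5 (Hoveyda–Grubbs II, toluene, 60 °C) should give 16, the E isomer being favoured as for methacrylate partners. The fallback sets out from 8 and returns at 16.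

Step 11. The γ-hydroxy ester may re-close to lactone 16 under the basic alkylation conditions or during handling. Fallback: no lactone is opened. Diol 7 is silylated at the primary hydroxyl (TESCl, imidazole, CH2Cl2, −20 °C) to give the TES ether F6. Pd-catalysed alkoxycarbonylation (Pd(OAc)2, dppf, CO, 4-methoxybenzyl alcohol, K2CO3, DMF, 60 °C) gives the 4-methoxybenzyl enoate F7. Conjugate addition of 14 with DBU gives the nitro adduct F8, not isolated, which loses HNO2 to give the TES-protected diester F9. AcOH/THF/H2O removes the TES group without base to give 18, which is acylated at once. The fallback sets out from 7 and returns at 18.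

**Further compounds**

F1 | step 14 | nitro adduct of 9 and 14: tert-butyl 2-({[tert-butyl(dimethyl)silyl]oxy}methyl)-3-nitro-3-[(6R,7S)-1-oxo-6-(propan-2-yl)-1,3,4,5,6,7-hexahydro-2-benzofuran-7-yl]propanoate | CC(C)(C)OC(=O)C(CO[Si](C)(C)C(C)(C)C)C([N+](=O)[O-])[C@H]1C2=C(CC[C@@H]1C(C)C)COC2=O
F2 | step 14 | tert-butyl (2E)-2-({[tert-butyl(dimethyl)silyl]oxy}methyl)-3-[(6R,7S)-1-oxo-6-(propan-2-yl)-1,3,4,5,6,7-hexahydro-2-benzofuran-7-yl]prop-2-enoate | CC(C)(C)OC(=O)/C(=C/[C@H]1C2=C(CC[C@@H]1C(C)C)COC2=O)CO[Si](C)(C)C(C)(C)C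
F3 | step 14 | (2E)-2-({[tert-butyl(dimethyl)silyl]oxy}methyl)-3-[(6R,7S)-1-oxo-6-(propan-2-yl)-1,3,4,5,6,7-hexahydro-2-benzofuran-7-yl]prop-2-enoic acid | OC(=O)/C(=C/[C@H]1C2=C(CC[C@@H]1C(C)C)COC2=O)CO[Si](C)(C)C(C)(C)C
F4 | step 10 | vinyl lactone, 7-ethenyl-3a-hydroxy-6-(propan-2-yl)octahydro-2-benzofuran-1-one (ring configured as in 16) | O=C1OC[C@]2(O)CC[C@H](C(C)C)[C@@H](C=C)[C@H]12
F5 | step 10 | tert-butyl 2-({[tert-butyl(dimethyl)silyl]oxy}methyl)prop-2-enoate | C=C(CO[Si](C)(C)C(C)(C)C)C(=O)OC(C)(C)C
F6 | step 11 | (1R,4R)-2-iodo-4-(propan-2-yl)-1-{[(triethylsilyl)oxy]methyl}cyclohex-2-en-1-ol | CC[Si](CC)(CC)OC[C@]1(O)CC[C@H](C(C)C)C=C1I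
F7 | step 11 | 4-methoxybenzyl 6-hydroxy-3-(propan-2-yl)-6-{[(triethylsilyl)oxy]methyl}cyclohex-1-ene-1-carboxylate (configured as in 7) | CC[Si](CC)(CC)OC[C@]1(O)CC[C@H](C(C)C)C=C1C(=O)OCc1ccc(OC)cc1
F8 | step 11 | nitro adduct of F7 and 14 (ring configured as in 18; epimers at the two chain carbons) | CC[Si](CC)(CC)OC[C@]1(O)CC[C@H](C(C)C)[C@@H](C(C(CO[Si](C)(C)C(C)(C)C)C(=O)OC(C)(C)C)[N+](=O)[O-])[C@@H]1C(=O)OCc1ccc(OC)cc1
F9 | step 11 | triethylsilyl ether of 18 at the primary hydroxyl | CC[Si](CC)(CC)OC[C@]1(O)CC[C@H](C(C)C)[C@@H](/C=C(\CO[Si](C)(C)C(C)(C)C)C(=O)OC(C)(C)C)[C@@H]1C(=O)OCc1ccc(OC)cc1
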